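**Plan**

- Retrosynthesis: the four O-benzyl groups and the 8-O-acetyl group are removed first on paper. Ring C is then opened at O1–C2 and its C4 carbonyl is stored as the C=N of an isoxazole. The isoxazole is cut at C3–C4 and at its O–C2 bond into a ring A nitrile oxide (C4 on C4a) and the enolate of an α-benzyloxy ring B ketone (C3 and C2).
- Forward: ring A is elaborated from 5-methoxyresorcinol (C8 oxygen by Dakin oxidation, C4 by directed lithiation and formylation, then oxime and nitrile oxide). The ring B ketone comes from an aryllithium and a Weinreb amide. The isoxazole is closed next, and ring C arises last by N–O cleavage and acid-mediated O1–C2 closure.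
- Enabling feature: C4 hangs on C4a, whose two neighbours C5 and C8a both carry oxygen, so the nitrile oxide is 2,6-dioxygenated and shielded against dimerisation. C3 carries oxygen, so the ketone partner has a single enolisable carbon.
- Protecting groups: O8 and O8a are both methoxymethyl ethers and O5 is a benzyl ether. One acid step frees 8-OH and 8a-OH, only 8a-OH can reach C2, and 8-OH is then the one hydroxyl left for acetylation.
- Stereochemistry: the target has no stereocentre. The oxime and enaminone geometries and the two sp3 carbons of the hydroxyisoxazoline are transient.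

Key step: step 9

Assumption: 4-bromo-1,2-bis(benzyloxy)benzene and 2-(benzyloxy)-N-methoxy-N-methylacetamide are taken as catalogue compounds, and nitrile oxide 11 is taken to be stable enough to handle in solution at 0 °C, as other 2,6-dialkoxybenzonitrile oxides are.

**Route**

Step 1
Reactants: 1 5-methoxyresorcinol
Product: 3 2,4-dihydroxy-6-methoxybenzaldehyde, via iminium chloride 2 (not isolated)
Conditions: POCl3, DMF, MeCN, 0 °C to rt; then H2O, 50 °C
Reagents that add atoms: N,N-dimethylformamide CN(C)C=O (formyl carbon); water O (formyl oxygen)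
Why: Vilsmeier–Haack formylation of a resorcinol goes para to one hydroxyl and ortho to the other rather than between the two (as orcinol does), and the iminium salt is hydrolysed by warm water.

Step 2
Reactants: 3 2,4-dihydroxy-6-methoxybenzaldehyde
Product: 4 4-(benzyloxy)-2-hydroxy-6-methoxybenzaldehyde
Conditions: BnBr (1.05 equiv), NaHCO3, NaI (cat.), MeCN, 70 °C
Reagents that add atoms: benzyl bromide BrCc1ccccc1
Why: Williamson etherification under weak base should alkylate only the more acidic 4-OH para to the formyl group, because the 2-OH is held in a hydrogen bond to the aldehyde.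

Step 3
Reactants: 4 4-(benzyloxy)-2-hydroxy-6-methoxybenzaldehyde
Product: 6 5-(benzyloxy)-3-methoxybenzene-1,2-diol, via aryl formate 5 (not isolated)
Conditions: 30% aq H2O2 (1.1 equiv), NaOH, THF/H2O, 0 °C, Ar; then 1 M HCl
Reagents that add atoms: hydrogen peroxide OO
Why: Dakin oxidation, in which the ortho-phenoxide drives aryl migration in the peroxide adduct and the aryl formate is saponified in the same flask, turning the formyl-bearing carbon into the future C8–O.

Step 4
Reactants: 6 5-(benzyloxy)-3-methoxybenzene-1,2-diol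
Product: 7 5-(benzyloxy)-1-methoxy-2,3-bis(methoxymethoxy)benzene
Conditions: MOMCl, i-Pr2NEt, CH2Cl2, 0 °C to rt
Reagents that add atoms: chloromethyl methyl ether COCCl
Why: Double O-alkylation of a catechol to its bis(methoxymethyl) ether is routine and is carried out at once on the air-sensitive crude diol.

Step 5
Reactants: 7 5-(benzyloxy)-1-methoxy-2,3-bis(methoxymethoxy)benzene
Product: 9 6-(benzyloxy)-4-methoxy-2,3-bis(methoxymethoxy)benzaldehyde, via aryllithium 8 (not isolated)
Conditions: n-BuLi, THF, −40 to 0 °C; DMF, −78 °C to rt; aq NH4Cl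
Reagents that add atoms: N,N-dimethylformamide CN(C)C=O
Why: Directed ortho-metalation, in which the methoxymethoxy group (the strongest director on the ring) has only one free ortho carbon, also flanked by the benzyloxy oxygen, so lithiation should prefer it over the carbon between OMe and OBn before DMF formylates the aryllithium.

Step 6
Reactants: 9 6-(benzyloxy)-4-methoxy-2,3-bis(methoxymethoxy)benzaldehyde
Product: 10 (E)-6-(benzyloxy)-4-methoxy-2,3-bis(methoxymethoxy)benzaldehyde oxime
Conditions: NH2OH·HCl, NaOAc, EtOH/H2O, rt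
Reagents that add atoms: hydroxylamine hydrochloride Cl.NO
Why: Oxime condensation of an aromatic aldehyde under acetate buffer is reliable even with two ortho substituents and leaves the acetal ethers untouched.

Step 7
Reactants: 10 (E)-6-(benzyloxy)-4-methoxy-2,3-bis(methoxymethoxy)benzaldehyde oxime
Product: 11 6-(benzyloxy)-4-methoxy-2,3-bis(methoxymethoxy)benzonitrile oxide
Conditions: PhI(OAc)2, CH2Cl2, 0 °C
Reagents that add atoms: none
Why: Hypervalent-iodine dehydrogenation of an aldoxime gives the nitrile oxide without the N-halo reagents that could halogenate the electron-rich ring carbon, and the two ortho oxygens should make the product persistent enough to be washed, concentrated cold and used directly.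

Step 8
Reactants: 12 4-bromo-1,2-bis(benzyloxy)benzene; 13 2-(benzyloxy)-N-methoxy-N-methylacetamide
Product: 15 2-(benzyloxy)-1-[3,4-bis(benzyloxy)phenyl]ethanone, via aryllithium 14 (not isolated)
Conditions: n-BuLi, THF, −78 °C; then 13, −78 to 0 °C; 1 M HCl
Reagents that add atoms: none
Why: Bromine–lithium exchange followed by Weinreb ketone synthesis, where the chelated tetrahedral adduct prevents a second addition.

Step 9
Reactants: 15 2-(benzyloxy)-1-[3,4-bis(benzyloxy)phenyl]ethanone; 11 6-(benzyloxy)-4-methoxy-2,3-bis(methoxymethoxy)benzonitrile oxide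
Product: 18 4-(benzyloxy)-3-[6-(benzyloxy)-4-methoxy-2,3-bis(methoxymethoxy)phenyl]-5-[3,4-bis(benzyloxy)phenyl]isoxazole, via lithium enolate 16 (not isolated), via hydroxyisoxazoline 17 (not isolated)
Conditions: 15, LiN(SiMe3)2, THF, −78 °C; then 11 in THF, −78 to 0 °C; aq NH4Cl; then pyridinium p-toluenesulfonate (cat.), 4 Å molecular sieves, toluene, 60 °C
Reagents that add atoms: none
Why: Proposed new method: the carbon of lithium enolate 16 attacks the electrophilic carbon of nitrile oxide 11 (C3–C4), the resulting oximate oxygen adds to the aryl ketone carbonyl (isoxazole O–C2) to give hemiketal 17, and acid-catalysed loss of water, eased by the electron-rich ring B on the carbinol carbon, aromatises the ring; the closest known reaction type is the condensation of aryl nitrile oxides with lithium or sodium enolates of α-substituted ketones to 5-hydroxyisoxazolines that dehydrate to 3,4,5-trisubstituted isoxazoles, and the new element is the α-benzyloxy group on the enolate. The only ring closed is the isoxazoline, by 5-exo-trig attack of oxygen on the C=O group. The two stereocentres of 17 form without control as a diastereomer mixture and both disappear on dehydration, so no element of stereocontrol is needed. The step needs regioselectivity (ring A on the carbon that becomes C4, ring B on the carbon that becomes C2), and polarity fixes it, because carbon bonds to carbon and oxygen to the carbonyl carbon. It also needs the nitrile oxide to outlive dimerisation to the furoxan, which the oxygen substituents on both ortho carbons (the future C5 and C8a) should secure by shielding the CNO carbon. Ketone 15 has a single enolisable carbon, so only one enolate can form.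

Step 10
Reactants: 18 4-(benzyloxy)-3-[6-(benzyloxy)-4-methoxy-2,3-bis(methoxymethoxy)phenyl]-5-[3,4-bis(benzyloxy)phenyl]isoxazole
Product: 19 (2E)-3-amino-2-(benzyloxy)-3-[6-(benzyloxy)-4-methoxy-2,3-bis(methoxymethoxy)phenyl]-1-[3,4-bis(benzyloxy)phenyl]prop-2-en-1-one (NH2 and C=O on the same side, hydrogen-bonded)
Conditions: Mo(CO)6, MeCN/H2O, 80 °C
Reagents that add atoms: none
Why: Reductive N–O cleavage of isoxazoles by zerovalent molybdenum carbonyl in wet acetonitrile gives β-enaminones and should leave benzyl and acetal ethers alone.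

Step 11
Reactants: 19 (2E)-3-amino-2-(benzyloxy)-3-[6-(benzyloxy)-4-methoxy-2,3-bis(methoxymethoxy)phenyl]-1-[3,4-bis(benzyloxy)phenyl]prop-2-en-1-one
Product: 21 3,5-bis(benzyloxy)-2-[3,4-bis(benzyloxy)phenyl]-8-hydroxy-7-methoxy-4H-chromen-4-one, via dihydroxy enaminone 20 (not isolated)
Conditions: 2 M aq HCl, MeOH/THF, 55 °C
Reagents that add atoms: water O
Why: Acid acetal cleavage frees 8-OH and 8a-OH, the 8a-OH adds to the ring B ketone carbon and water is lost (O1–C2), and the 4-iminium hydrolyses to the C4 ketone, which is the usual cyclodehydration of o-hydroxyaryl β-enaminones to chromones; the C5 benzyl ether blocks the alternative closure.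

Step 12
Reactants: 21 3,5-bis(benzyloxy)-2-[3,4-bis(benzyloxy)phenyl]-8-hydroxy-7-methoxy-4H-chromen-4-one
Product: 22 3,5-bis(benzyloxy)-2-[3,4-bis(benzyloxy)phenyl]-7-methoxy-4-oxo-4H-chromen-8-yl acetate
Conditions: Ac2O, pyridine, DMAP (cat.), CH2Cl2, 0 °C to rt
Reagents that add atoms: acetic anhydride CC(=O)OC(C)=O
Why: DMAP-catalysed O-acylation of the only free hydroxyl in the molecule places the acetate at C8 without any selectivity question.

Step 13
Reactants: 22 3,5-bis(benzyloxy)-2-[3,4-bis(benzyloxy)phenyl]-7-methoxy-4-oxo-4H-chromen-8-yl acetate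
Product: 23 gossypetin 7-methyl ether 8-acetate
Conditions: H2 (1 atm), 10% Pd/C (palladium metal on carbon), EtOAc/THF, rt
Reagents that add atoms: none
Why: Catalytic hydrogenolysis should remove all four benzyl ethers while sparing the aryl acetate and the flavonol C2=C3 bond; the aprotic solvent prevents ester solvolysis, and the acetate has no neighbouring free hydroxyl to migrate to, since C7 carries OMe.

**Compound list**

1 | 5-methoxyresorcinol (5-methoxybenzene-1,3-diol) | COc1cc(O)cc(O)c1 | starting material
2 | N-[(2,4-dihydroxy-6-methoxyphenyl)methylidene]-N-methylmethanaminium chloride (not isolated) | C[N+](C)=Cc1c(O)cc(O)cc1OC.[Cl-] | intermediate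
3 | 2,4-dihydroxy-6-methoxybenzaldehyde | COc1cc(O)cc(O)c1C=O | intermediate
4 | 4-(benzyloxy)-2-hydroxy-6-methoxybenzaldehyde | COc1cc(OCc2ccccc2)cc(O)c1C=O | intermediate
5 | 4-(benzyloxy)-2-hydroxy-6-methoxyphenyl formate (not isolated) | COc1cc(OCc2ccccc2)cc(O)c1OC=O | intermediate
6 | 5-(benzyloxy)-3-methoxybenzene-1,2-diol | COc1cc(OCc2ccccc2)cc(O)c1O | intermediate
7 | 5-(benzyloxy)-1-methoxy-2,3-bis(methoxymethoxy)benzene | COCOc1cc(OCc2ccccc2)cc(OC)c1OCOC | intermediate
8 | [6-(benzyloxy)-4-methoxy-2,3-bis(methoxymethoxy)phenyl]lithium (not isolated) | [Li]c1c(OCc2ccccc2)cc(OC)c(OCOC)c1OCOC | intermediate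
9 | 6-(benzyloxy)-4-methoxy-2,3-bis(methoxymethoxy)benzaldehyde | O=Cc1c(OCc2ccccc2)cc(OC)c(OCOC)c1OCOC | intermediate
10 | (E)-6-(benzyloxy)-4-methoxy-2,3-bis(methoxymethoxy)benzaldehyde oxime | O/N=C/c1c(OCc2ccccc2)cc(OC)c(OCOC)c1OCOC | intermediate
11 | 6-(benzyloxy)-4-methoxy-2,3-bis(methoxymethoxy)benzonitrile oxide | [O-][N+]#Cc1c(OCc2ccccc2)cc(OC)c(OCOC)c1OCOC | intermediate
12 | 4-bromo-1,2-bis(benzyloxy)benzene | Brc1ccc(OCc2ccccc2)c(OCc2ccccc2)c1 | starting material
13 | 2-(benzyloxy)-N-methoxy-N-methylacetamide | CON(C)C(=O)COCc1ccccc1 | starting material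
14 | [3,4-bis(benzyloxy)phenyl]lithium (not isolated) | [Li]c1ccc(OCc2ccccc2)c(OCc2ccccc2)c1 | intermediate
15 | 2-(benzyloxy)-1-[3,4-bis(benzyloxy)phenyl]ethanone | O=C(COCc1ccccc1)c1ccc(OCc2ccccc2)c(OCc2ccccc2)c1 | intermediate
16 | lithium (Z)-2-(benzyloxy)-1-[3,4-bis(benzyloxy)phenyl]ethenolate (not isolated) | [Li]O/C(=C\OCc1ccccc1)c1ccc(OCc2ccccc2)c(OCc2ccccc2)c1 | intermediate
17 | 4-(benzyloxy)-3-[6-(benzyloxy)-4-methoxy-2,3-bis(methoxymethoxy)phenyl]-5-[3,4-bis(benzyloxy)phenyl]-4,5-dihydroisoxazol-5-ol (racemic diastereomer mixture, not isolated) | COCOc1c(OCOC)c(OC)cc(OCc2ccccc2)c1C1=NOC(O)(c2ccc(OCc3ccccc3)c(OCc3ccccc3)c2)C1OCc1ccccc1 | intermediate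
18 | 4-(benzyloxy)-3-[6-(benzyloxy)-4-methoxy-2,3-bis(methoxymethoxy)phenyl]-5-[3,4-bis(benzyloxy)phenyl]isoxazole | COCOc1c(OCOC)c(OC)cc(OCc2ccccc2)c1-c1noc(-c2ccc(OCc3ccccc3)c(OCc3ccccc3)c2)c1OCc1ccccc1 | intermediate
19 | (2E)-3-amino-2-(benzyloxy)-3-[6-(benzyloxy)-4-methoxy-2,3-bis(methoxymethoxy)phenyl]-1-[3,4-bis(benzyloxy)phenyl]prop-2-en-1-one | COCOc1c(OCOC)c(OC)cc(OCc2ccccc2)c1/C(N)=C(\OCc1ccccc1)C(=O)c1ccc(OCc2ccccc2)c(OCc2ccccc2)c1 | intermediate
20 | (2E)-3-amino-2-(benzyloxy)-3-[6-(benzyloxy)-2,3-dihydroxy-4-methoxyphenyl]-1-[3,4-bis(benzyloxy)phenyl]prop-2-en-1-one (not isolated) | Oc1c(O)c(OC)cc(OCc2ccccc2)c1/C(N)=C(\OCc1ccccc1)C(=O)c1ccc(OCc2ccccc2)c(OCc2ccccc2)c1 | intermediate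
21 | 3,5-bis(benzyloxy)-2-[3,4-bis(benzyloxy)phenyl]-8-hydroxy-7-methoxy-4H-chromen-4-one | COc1cc(OCc2ccccc2)c2c(=O)c(OCc3ccccc3)c(-c3ccc(OCc4ccccc4)c(OCc4ccccc4)c3)oc2c1O | intermediate
22 | 3,5-bis(benzyloxy)-2-[3,4-bis(benzyloxy)phenyl]-7-methoxy-4-oxo-4H-chromen-8-yl acetate | COc1cc(OCc2ccccc2)c2c(=O)c(OCc3ccccc3)c(-c3ccc(OCc4ccccc4)c(OCc4ccccc4)c3)oc2c1OC(C)=O | intermediate
23 | gossypetin 7-methyl ether 8-acetate (2-(3,4-dihydroxyphenyl)-3,5-dihydroxy-7-methoxy-4-oxo-4H-chromen-8-yl acetate) | COc1cc(O)c2c(=O)c(O)c(-c3ccc(O)c(O)c3)oc2c1OC(C)=O | target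

**Step count and risks**

Total step count: 13. Longest linear sequence: 12 (steps 1 to 7, then 9 to 13); step 8 is the one-step side branch.

Steps most likely to fail:

1. Step 9 (the step carrying the label). The α-benzyloxy enolate may add too slowly to the hindered nitrile oxide, so that the dipole dimerises or rearranges to the isocyanate, or the hemiketal may resist clean dehydration. The fallback uses only known reactions and sets out from aldehyde 9 and ketone 15. Aldol addition of lithium enolate 16 to 9 at −78 °C should give 2-(benzyloxy)-3-[6-(benzyloxy)-4-methoxy-2,3-bis(methoxymethoxy)phenyl]-1-[3,4-bis(benzyloxy)phenyl]-3-hydroxypropan-1-one F1 as a diastereomer mixture of no consequence. Dess–Martin oxidation should then give 2-(benzyloxy)-1-[6-(benzyloxy)-4-methoxy-2,3-bis(methoxymethoxy)phenyl]-3-[3,4-bis(benzyloxy)phenyl]propane-1,3-dione F2. The acid treatment of step 11 (2 M HCl, MeOH/THF) removes both acetal ethers and cyclodehydrates the diketone, so the route is rejoined at flavone 21.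

2. Step 5. Lithiation may occur at the ring carbon between OMe and OBn, or at the benzylic CH2 of the benzyl ether with Wittig rearrangement. The fallback sets out from catechol 6. Magnesium phenoxide-directed ortho-formylation (MgCl2, Et3N, paraformaldehyde, MeCN, reflux) can only strike the one ring carbon ortho to a free hydroxyl and should give 6-(benzyloxy)-2,3-dihydroxy-4-methoxybenzaldehyde F3. Double protection with MOMCl and i-Pr2NEt then rejoins the route at aldehyde 9.

3. Step 3. The very electron-rich catechol may be over-oxidised to quinones under alkaline peroxide. The fallback sets out from 4 and never forms a free catechol. Protection of the 2-OH (MOMCl, i-Pr2NEt) gives 4-(benzyloxy)-2-methoxy-6-(methoxymethoxy)benzaldehyde F4. Baeyer–Villiger oxidation with mCPBA in CH2Cl2 gives 4-(benzyloxy)-2-methoxy-6-(methoxymethoxy)phenyl formate F5. Methanolysis with K2CO3 (cat.) in MeOH gives 4-(benzyloxy)-2-methoxy-6-(methoxymethoxy)phenol F6, and a second MOM protection rejoins the route at 7.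

**Further compounds**

F1 | step 9 | 2-(benzyloxy)-3-[6-(benzyloxy)-4-methoxy-2,3-bis(methoxymethoxy)phenyl]-1-[3,4-bis(benzyloxy)phenyl]-3-hydroxypropan-1-one (diastereomer mixture) | COCOc1c(OCOC)c(OC)cc(OCc2ccccc2)c1C(O)C(OCc1ccccc1)C(=O)c1ccc(OCc2ccccc2)c(OCc2ccccc2)c1
F2 | step 9 | 2-(benzyloxy)-1-[6-(benzyloxy)-4-methoxy-2,3-bis(methoxymethoxy)phenyl]-3-[3,4-bis(benzyloxy)phenyl]propane-1,3-dione | COCOc1c(OCOC)c(OC)cc(OCc2ccccc2)c1C(=O)C(OCc1ccccc1)C(=O)c1ccc(OCc2ccccc2)c(OCc2ccccc2)c1
F3 | step 5 | 6-(benzyloxy)-2,3-dihydroxy-4-methoxybenzaldehyde | O=Cc1c(OCc2ccccc2)cc(OC)c(O)c1O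
F4 | step 3 | 4-(benzyloxy)-2-methoxy-6-(methoxymethoxy)benzaldehyde | COCOc1cc(OCc2ccccc2)cc(OC)c1C=O
F5 | step 3 | 4-(benzyloxy)-2-methoxy-6-(methoxymethoxy)phenyl formate | COCOc1cc(OCc2ccccc2)cc(OC)c1OC=O
F6 | step 3 | 4-(benzyloxy)-2-methoxy-6-(methoxymethoxy)phenol | COCOc1cc(OCc2ccccc2)cc(OC)c1O
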